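The carbocycle is closed last, at C5–C6 (isochromene numbering), onto a finished pyran. The plan reads C6(=O)–C7(CH3)(O) as a lactic acid unit and C5 as the γ-carbon of the C8 ketone through the C8a=C4a bond that the carbocycle shares with the pyran. The key step is a vinylogous Dieckmann cyclisation: the γ-dienolate carbon C5 attacks the carbonyl of a lactate pivalaldehyde acetal (1,3-dioxolan-4-one). One operation closes the six-membered ring, turns the temporary acetal ring into the C6 ketone with loss of pivalaldehyde and unveils the C7 alkoxide. The precursor is a pyranyl ketone of that acetal; C7 is set one step earlier by self-regeneration of the lactate stereocentre, C3 comes from (R)-3-hydroxybutanoate.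

Key step: step 7

Remarks on the chemistry:
- Ring atoms are named C1, O2, C3, C4, C4a, C5, C6, C7, C8, C8a throughout; the target is (3R,7R).
- Compound 17 is written as the diketone; it should exist largely as its 6-hydroxy dienone tautomer.
- LDA is taken as a bought solution.

Step 1
Reactants: 1 ethyl (3R)-3-hydroxybutanoate; 2 tert-butyl acetate
Product: 4 tert-butyl (5R)-5-hydroxy-3-oxohexanoate, via lithium tert-butyl acetate enolate 3 (not isolated)
Conditions: LDA (3.5 equiv), 2 (3.5 equiv), THF, −78 °C; then 1, −78 → −30 °C; aq. NH4Cl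
Reagents that add atoms: none
Why: Crossed Claisen condensation: the excess lithium enolate first deprotonates the hydroxyl and then acylates at the ethyl ester, and the product sits as its β-keto ester enolate until the quench, so the C3 stereocentre (R) is carried over unchanged.

Step 2
Reactants: 4 tert-butyl (5R)-5-hydroxy-3-oxohexanoate
Product: 6 tert-butyl (2R)-2-methyl-4-oxo-3,4-dihydro-2H-pyran-5-carboxylate, via enaminone 5 (not isolated)
Conditions: Me2NCH(OMe)2 (1.3 equiv), toluene, rt
Reagents that add atoms: N,N-dimethylformamide dimethyl acetal, COC(OC)N(C)C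
Why: Condensation of the active methylene with the amide acetal gives enaminone 5, whose δ-hydroxyl displaces dimethylamine by 6-endo addition–elimination (a known cyclocondensation of δ-hydroxy β-keto esters to 2,3-dihydro-4H-pyran-4-ones), which installs C1 and closes the pyran without touching C3.

Step 3
Reactants: 6 tert-butyl (2R)-2-methyl-4-oxo-3,4-dihydro-2H-pyran-5-carboxylate
Product: 8 tert-butyl (6R)-6-methyl-4-[(trifluoromethanesulfonyl)oxy]-5,6-dihydro-2H-pyran-3-carboxylate, via lithium enolate 7 (not isolated)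
Conditions: L-Selectride (1.1 equiv), THF, −78 °C; then PhNTf2 (1.2 equiv), −78 °C → rt; aq. NH4Cl
Reagents that add atoms: N-phenylbis(trifluoromethanesulfonimide), O=S(=O)(N(c1ccccc1)S(=O)(=O)C(F)(F)F)C(F)(F)F
Why: 1,4-Hydride addition to the alkoxymethylene β-keto ester gives the regiodefined enolate 7, which is O-sulfonylated by PhNTf2 (conjugate reduction–enolate triflation), so the enol triflate double bond lies at C4a=C8a and C1 is left as CH2.

Step 4
Reactants: 8 tert-butyl (6R)-6-methyl-4-[(trifluoromethanesulfonyl)oxy]-5,6-dihydro-2H-pyran-3-carboxylate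
Product: 9 tert-butyl (6R)-4,6-dimethyl-5,6-dihydro-2H-pyran-3-carboxylate
Conditions: MeMgBr (1.5 equiv), Fe(acac)3 (5 mol %), THF/NMP, −30 °C
Reagents that add atoms: methylmagnesium bromide, C[Mg]Br
Why: Iron-catalysed Kumada-type cross-coupling of an alkenyl triflate with a methyl Grignard reagent is fast at −30 °C and tolerates the tert-butyl ester; it installs C5 as the methyl group cis to the ester.

Step 5
Reactants: 10 (R)-lactic acid; 11 pivalaldehyde
Product: 12 (2R,5R)-2-tert-butyl-5-methyl-1,3-dioxolan-4-one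
Conditions: 11 (1.5 equiv), TsOH·H2O (cat.), H2SO4 (cat.), pentane, reflux with azeotropic removal of water; crystallisation from pentane at −78 °C
Reagents that add atoms: none
Why: Acid-catalysed acetalisation of the α-hydroxy acid with removal of water gives the 1,3-dioxolan-4-one, the cis isomer being favoured and purified by crystallisation; the acetal carbon now stores the lactate chirality (self-regeneration of stereocentres).

Step 6
Reactants: 9 tert-butyl (6R)-4,6-dimethyl-5,6-dihydro-2H-pyran-3-carboxylate; 12 (2R,5R)-2-tert-butyl-5-methyl-1,3-dioxolan-4-one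
Product: 15 (2R,5S)-2-tert-butyl-5-[(6R)-4,6-dimethyl-5,6-dihydro-2H-pyran-3-carbonyl]-5-methyl-1,3-dioxolan-4-one, via acid chloride 13 (not isolated), via lithium dioxolanone enolate 14 (not isolated)
Conditions: 9, SOCl2 (neat), rt, then evaporation; 12, LDA (1.05 equiv), THF, −78 °C; then 13 in THF, −78 °C; AcOH quench
Reagents that add atoms: none
Why: Thionyl chloride turns the tert-butyl ester directly into acid chloride 13, which C-acylates lithium enolate 14 (crossed Claisen acylation) on the face anti to the tert-butyl group, so the acyl group takes the place of the lactate hydrogen and C7 is set with the configuration needed for (7R); the product cannot enolise at C7, so it neither epimerises nor consumes a second equivalent of enolate.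

Step 7
Reactants: 15 (2R,5S)-2-tert-butyl-5-[(6R)-4,6-dimethyl-5,6-dihydro-2H-pyran-3-carbonyl]-5-methyl-1,3-dioxolan-4-one
Product: 17 (3R,7R)-7-hydroxy-3,7-dimethyl-3,4-dihydro-1H-isochromene-6,8(5H,7H)-dione, via potassium γ-dienolate 16 (not isolated)
Conditions: t-BuOK (2.5 equiv), THF/t-BuOH (10:1), −40 → 0 °C; then cold 1 M HCl
Reagents that add atoms: none
Why: t-BuOK reversibly deprotonates the γ-methyl group (C5) of the C8 enone, which has no α-hydrogen; dienolate 16 attacks the lactone carbonyl C6 through C5, the tetrahedral intermediate expels the acetal oxygen, the hemiacetal alkoxide loses pivalaldehyde, and the product is held as its stabilised vinylogous 1,3-dione enolate until the quench. This is an intramolecular vinylogous Claisen (Dieckmann) condensation, and 1,3-dioxolan-4-ones are known to acylate enolates and organometallics at the lactone carbonyl with release of the carbonyl component. The carbocycle closes in the 6-(enolendo)-exo-trig mode. No new stereocentre is formed: C7 is quaternary and cannot enolise, so the configuration from step 6 is carried through, and C3 is remote from every acidic site. The step needs site selectivity for C5 over C4, C8a and oxygen, and the substrate secures it because only C5 reaches C6 through a six-membered transition state (C8a or O would close four-membered rings, C4 an anti-Bredt bicycle). The dienolate isomers interconvert by proton exchange with t-BuOH, so the geometry with C7 cis to C4a is funnelled to product.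

Step 8
Reactants: 17 (3R,7R)-7-hydroxy-3,7-dimethyl-3,4-dihydro-1H-isochromene-6,8(5H,7H)-dione
Product: 18 (3R,7R)-7-hydroxy-3,7-dimethyl-3,4-dihydro-6H-isochromene-6,8(7H)-dione
Conditions: DDQ (1.05 equiv), CH2Cl2, 0 °C → rt
Reagents that add atoms: none
Why: DDQ abstracts hydride from C1, which is α to the ring oxygen and vinylogously conjugated to the 6-enol of 17, and loss of the enol proton from the resulting oxocarbenium ion gives the C1=C8a enol ether and the C4a=C5 enone (dehydrogenation as in DDQ oxidation of isochromans and p-alkoxybenzyl ethers); C3 and C7 are not involved.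

Step 9
Reactants: 18 (3R,7R)-7-hydroxy-3,7-dimethyl-3,4-dihydro-6H-isochromene-6,8(7H)-dione; 19 (9Z,12Z)-octadeca-9,12-dienoyl chloride
Product: 20 (3R,7R)-3,7-dimethyl-6,8-dioxo-3,4,7,8-tetrahydro-6H-isochromen-7-yl (9Z,12Z)-octadeca-9,12-dienoate
Conditions: 19 (1.5 equiv), Et3N, DMAP (0.2 equiv), CH2Cl2, 0 °C → rt, under argon
Reagents that add atoms: none
Why: DMAP-catalysed acylation of the tertiary alcohol by the acid chloride (nucleophilic acyl-transfer catalysis) under mild base leaves the vinylogous ester, both stereocentres and the skipped (Z,Z)-diene untouched.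

Compound list
1 | ethyl (3R)-3-hydroxybutanoate | C[C@@H](O)CC(=O)OCC | starting material
2 | tert-butyl acetate | CC(=O)OC(C)(C)C | starting material
3 | lithium enolate of tert-butyl acetate | C=C([O-])OC(C)(C)C.[Li+] | intermediate
4 | tert-butyl (5R)-5-hydroxy-3-oxohexanoate | C[C@@H](O)CC(=O)CC(=O)OC(C)(C)C | intermediate
5 | tert-butyl (5R)-2-[(dimethylamino)methylidene]-5-hydroxy-3-oxohexanoate | C[C@@H](O)CC(=O)C(=CN(C)C)C(=O)OC(C)(C)C | intermediate
6 | tert-butyl (2R)-2-methyl-4-oxo-3,4-dihydro-2H-pyran-5-carboxylate | C[C@@H]1CC(=O)C(=CO1)C(=O)OC(C)(C)C | intermediate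
7 | lithium (2R)-5-(tert-butoxycarbonyl)-2-methyl-3,6-dihydro-2H-pyran-4-olate | C[C@@H]1CC([O-])=C(CO1)C(=O)OC(C)(C)C.[Li+] | intermediate
8 | tert-butyl (6R)-6-methyl-4-[(trifluoromethanesulfonyl)oxy]-5,6-dihydro-2H-pyran-3-carboxylate | C[C@@H]1CC(OS(=O)(=O)C(F)(F)F)=C(CO1)C(=O)OC(C)(C)C | intermediate
9 | tert-butyl (6R)-4,6-dimethyl-5,6-dihydro-2H-pyran-3-carboxylate | C[C@@H]1CC(C)=C(CO1)C(=O)OC(C)(C)C | intermediate
10 | (R)-lactic acid | C[C@@H](O)C(=O)O | starting material
11 | pivalaldehyde | CC(C)(C)C=O | starting material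
12 | (2R,5R)-2-tert-butyl-5-methyl-1,3-dioxolan-4-one | C[C@H]1O[C@@H](C(C)(C)C)OC1=O | intermediate
13 | (6R)-4,6-dimethyl-5,6-dihydro-2H-pyran-3-carbonyl chloride | C[C@@H]1CC(C)=C(CO1)C(Cl)=O | intermediate
14 | lithium (2R)-2-tert-butyl-5-methyl-1,3-dioxol-4-olate | CC1=C([O-])O[C@H](C(C)(C)C)O1.[Li+] | intermediate
15 | (2R,5S)-2-tert-butyl-5-[(6R)-4,6-dimethyl-5,6-dihydro-2H-pyran-3-carbonyl]-5-methyl-1,3-dioxolan-4-one | C[C@@H]1CC(C)=C(CO1)C(=O)[C@]2(C)O[C@@H](C(C)(C)C)OC2=O | intermediate
16 | potassium γ-dienolate of 15 (C5 exocyclic methylene, enolate at C8) | C=C1C[C@@H](C)OCC1=C([O-])[C@]2(C)O[C@@H](C(C)(C)C)OC2=O.[K+] | intermediate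
17 | (3R,7R)-7-hydroxy-3,7-dimethyl-3,4-dihydro-1H-isochromene-6,8(5H,7H)-dione | C[C@@H]1CC2=C(CO1)C(=O)[C@](C)(O)C(=O)C2 | intermediate
18 | (3R,7R)-7-hydroxy-3,7-dimethyl-3,4-dihydro-6H-isochromene-6,8(7H)-dione | O[C@]1(C)C(=O)C=C2C[C@@H](C)OC=C2C1=O | intermediate
19 | (9Z,12Z)-octadeca-9,12-dienoyl chloride (linoleoyl chloride) | CCCCC/C=C\C/C=C\CCCCCCCC(Cl)=O | starting material
20 | (3R,7R)-3,7-dimethyl-6,8-dioxo-3,4,7,8-tetrahydro-6H-isochromen-7-yl (9Z,12Z)-octadeca-9,12-dienoate | CCCCC/C=C\C/C=C\CCCCCCCC(=O)O[C@]1(C)C(=O)C=C2C[C@@H](C)OC=C2C1=O | target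

Total step count: 9. Longest linear sequence: 8 steps (1 → 4 → 6 → 8 → 9 → 15 → 17 → 18 → 20; step 5 is the side branch).

Steps most likely to fail

1. Step 7 (key step). Alkoxide may attack the C8 ketone or the acetal lactone of the non-enolisable β-keto lactone (retro-Claisen cleavage) faster than γ-deprotonation and ring closure, and the freed C7 alkoxide may undergo an acyloin-type shift before the quench. The fallback sets out from 15 and comes back at 17; it removes the acetal without base, keeps C7–O capped and closes the ring with a non-nucleophilic base onto a simple ester. Acid-catalysed methanolysis (MeOH, cat. TsOH, 40 °C) should give methyl (2S)-3-[(6R)-4,6-dimethyl-5,6-dihydro-2H-pyran-3-yl]-2-hydroxy-2-methyl-3-oxopropanoate F1. Silylation (TESOTf, 2,6-lutidine, CH2Cl2) should give methyl (2S)-3-[(6R)-4,6-dimethyl-5,6-dihydro-2H-pyran-3-yl]-2-methyl-3-oxo-2-[(triethylsilyl)oxy]propanoate F2. Dieckmann closure of its γ-dienolate (KHMDS, THF, −78 → 0 °C) should give (3R,7R)-3,7-dimethyl-7-[(triethylsilyl)oxy]-3,4-dihydro-1H-isochromene-6,8(5H,7H)-dione F3, and HF·pyridine should free 17.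

2. Step 6. The hindered, tetrasubstituted acid chloride may be deprotonated at its γ-positions by the enolate (vinylketene formation) or acylate the enolate on oxygen, and the enolate may decompose before the slow C-acylation. The fallback sets out from 9 and comes back at 15; it replaces the acylation by an aldol addition and an oxidation. DIBAL-H (CH2Cl2, −78 °C) should give [(6R)-4,6-dimethyl-5,6-dihydro-2H-pyran-3-yl]methanol F4, and MnO2 should give (6R)-4,6-dimethyl-5,6-dihydro-2H-pyran-3-carbaldehyde F5. Aldol addition of enolate 14 to F5 at −78 °C, again anti to the tert-butyl group, should give (2R,5S)-2-tert-butyl-5-{hydroxy[(6R)-4,6-dimethyl-5,6-dihydro-2H-pyran-3-yl]methyl}-5-methyl-1,3-dioxolan-4-one F6 as a mixture at the carbinol carbon, and DMP oxidation should converge both epimers on 15.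

3. Step 8. DDQ may go on to dehydrogenate C3–C4, or the electron-rich dienol of 17 may be oxidised or dimerise by paths other than hydride loss from C1. The fallback sets out from 17 and comes back at 18; it replaces hydride abstraction by a palladium enolate β-hydride elimination. TMSOTf/Et3N should give (3R,7R)-3,7-dimethyl-6,7-bis[(trimethylsilyl)oxy]-3,4-dihydro-1H-isochromen-8(7H)-one F7. Pd(OAc)2 in MeCN (Saegusa–Ito oxidation; palladium migrates over the C5–C4a–C8a allyl unit and eliminates a C1 hydrogen) should give (3R,7R)-3,7-dimethyl-7-[(trimethylsilyl)oxy]-3,4-dihydro-6H-isochromene-6,8(7H)-dione F8, and HF·pyridine should give 18.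

Further compounds
F1 | step 7 | methyl (2S)-3-[(6R)-4,6-dimethyl-5,6-dihydro-2H-pyran-3-yl]-2-hydroxy-2-methyl-3-oxopropanoate | C[C@@H]1CC(C)=C(CO1)C(=O)[C@](C)(O)C(=O)OC
F2 | step 7 | methyl (2S)-3-[(6R)-4,6-dimethyl-5,6-dihydro-2H-pyran-3-yl]-2-methyl-3-oxo-2-[(triethylsilyl)oxy]propanoate | C[C@@H]1CC(C)=C(CO1)C(=O)[C@](C)(O[Si](CC)(CC)CC)C(=O)OC
F3 | step 7 | (3R,7R)-3,7-dimethyl-7-[(triethylsilyl)oxy]-3,4-dihydro-1H-isochromene-6,8(5H,7H)-dione | C[C@@H]1CC2=C(CO1)C(=O)[C@](C)(O[Si](CC)(CC)CC)C(=O)C2
F4 | step 6 | [(6R)-4,6-dimethyl-5,6-dihydro-2H-pyran-3-yl]methanol | C[C@@H]1CC(C)=C(CO)CO1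
F5 | step 6 | (6R)-4,6-dimethyl-5,6-dihydro-2H-pyran-3-carbaldehyde | C[C@@H]1CC(C)=C(C=O)CO1
F6 | step 6 | (2R,5S)-2-tert-butyl-5-{hydroxy[(6R)-4,6-dimethyl-5,6-dihydro-2H-pyran-3-yl]methyl}-5-methyl-1,3-dioxolan-4-one | C[C@@H]1CC(C)=C(CO1)C(O)[C@]2(C)O[C@@H](C(C)(C)C)OC2=O
F7 | step 8 | (3R,7R)-3,7-dimethyl-6,7-bis[(trimethylsilyl)oxy]-3,4-dihydro-1H-isochromen-8(7H)-one | C[C@@H]1CC2=C(CO1)C(=O)[C@](C)(O[Si](C)(C)C)C(O[Si](C)(C)C)=C2
F8 | step 8 | (3R,7R)-3,7-dimethyl-7-[(trimethylsilyl)oxy]-3,4-dihydro-6H-isochromene-6,8(7H)-dione | C[Si](C)(C)O[C@]1(C)C(=O)C=C2C[C@@H](C)OC=C2C1=O
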